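**Assumptions (one line):** The starting material is natural (2E,7R,11R)-phytol, which is commercially available at ≥95% E. Pd precatalysts and biaryl phosphine ligands count as commercial. Only compounds that supply skeleton atoms are numbered; reagents that leave atoms in a product are given with SMILES in the step.

## Retrosynthetic overview
1. The chroman ring is formed last, by disconnecting the C8a–O bond. This is a stereoretentive Pd-catalysed etherification of a tertiary alcohol onto an aryl triflate. The C2 centre is therefore fixed in an acyclic tertiary carbinol before any ring exists.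
2. That homobenzylic tertiary alcohol comes from Mizoroki–Heck coupling of an aryl iodide with (3R,7R,11R)-isophytol, followed by hydrogenation.
3. Isophytol is made from phytol by Sharpless asymmetric epoxidation, then epoxy iodide formation, then Zn reductive opening. Phytol supplies C4′ and C8′ (7R,11R) unchanged and, through the epoxidation, the future C2.
4. The arene is 2,5-dimethylhydroquinone, converted to its mono-pivalate, then ortho-iodinated next to the free OH, then triflated. The only ring formed is the chroman, and the benzene ring is present from the start.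

## Route

**Step 1**
Reactants: 1 (2E,7R,11R)-phytol
Product: 2 (2R,3R,7R,11R)-2,3-epoxy-3,7,11,15-tetramethylhexadecan-1-ol
Conditions: Ti(OiPr)4 (10 mol%), D-(−)-DET (12 mol%), TBHP, 3 Å MS, CH2Cl2, −20 °C
Reagents that add atoms: tert-butyl hydroperoxide, CC(C)(C)OO (supplies the epoxide O)
Why: Sharpless asymmetric epoxidation of the (E)-trisubstituted allylic alcohol is directed by the CH2OH group, so D-tartrate fixes the tertiary C3 (future C2 of the target) as R without relying on Me versus alkyl discrimination.

**Step 2**
Reactants: 2
Product: 3 (2S,3R,7R,11R)-2,3-epoxy-1-iodo-3,7,11,15-tetramethylhexadecane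
Conditions: PPh3, I2, imidazole, Et2O/MeCN (3:1), 0 °C → rt
Reagents that add atoms: iodine, II
Why: Appel-type iodination of the primary alcohol leaves the epoxide carbons untouched. The descriptor at C2 changes from R to S only because iodine raises the CIP priority of C1.

**Step 3**
Reactants: 3
Product: 4 (3R,7R,11R)-3,7,11,15-tetramethylhexadec-1-en-3-ol [(3R,7R,11R)-isophytol]
Conditions: Zn dust (activated), cat. NaI, EtOH, reflux
Reagents that add atoms: none
Why: Boord-type reductive ring opening of the 2,3-epoxy iodide forms the terminal C=C and leaves the oxygen on C3, so the tertiary carbinol keeps its configuration because the C3–O bond is never broken.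

**Step 4**
Reactants: 5 2,5-dimethylbenzene-1,4-diol (2,5-dimethylhydroquinone)
Product: 6 4-hydroxy-2,5-dimethylphenyl pivalate
Conditions: PivCl (1.0 equiv), Et3N, CH2Cl2, 0 °C
Reagents that add atoms: pivaloyl chloride, CC(C)(C)C(=O)Cl
Why: Statistical mono-acylation of the symmetric diol (about 50% yield, diol recycled) leaves one phenol free to direct iodination and later carry the triflate.

**Step 5**
Reactants: 6
Product: 7 4-hydroxy-3-iodo-2,5-dimethylphenyl pivalate
Conditions: NIS, cat. TsOH·H2O, MeCN, rt
Reagents that add atoms: N-iodosuccinimide, O=C1CCC(=O)N1I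
Why: Electrophilic aromatic iodination goes ortho to the free, strongly activating OH, which is the only CH ortho to it. The pivalate-bearing oxygen is much less activating, and this gives the C4a halogen with the correct 5,8-dimethyl pattern.

**Step 6**
Reactants: 7
Product: 8 3-iodo-2,5-dimethyl-4-(trifluoromethanesulfonyloxy)phenyl pivalate
Conditions: Tf2O, pyridine, CH2Cl2, 0 °C
Reagents that add atoms: triflic anhydride, O=S(=O)(OS(=O)(=O)C(F)(F)F)C(F)(F)F
Why: Phenol triflation makes C8a a Pd-reactive electrophile, and the C–I bond is kept for chemoselective Heck coupling.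

**Step 7**
Reactants: 4 isophytol, 8 aryl iodide/triflate
Product: 9 3-[(1E,3R,7R,11R)-3-hydroxy-3,7,11,15-tetramethylhexadec-1-en-1-yl]-2,5-dimethyl-4-(triflyloxy)phenyl pivalate
Conditions: Pd(OAc)2 (5 mol%), n-Bu4NCl, NaHCO3, DMF, 90 °C
Reagents that add atoms: none
Why: Jeffery-type Mizoroki–Heck reaction is chemoselective for Ar–I over Ar–OTf, and the tertiary carbinol has no α-H, so β-H elimination gives the styrene and the stereocentre is untouched.

**Step 8**
Reactants: 9
Product: 10 (3R,7R,11R)-1-[4-(triflyloxy)-2,5-dimethyl-3-… aryl]-3,7,11,15-tetramethylhexadecan-3-ol, i.e. the homobenzylic tertiary alcohol with OPiv retained. Full structure: see SMILES in the compound list.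
Conditions: H2 (1 atm), 10% Pd/C, EtOAc, rt
Reagents that add atoms: none (H2 adds only hydrogen)
Why: Catalytic hydrogenation of the disubstituted styrenyl C=C under neutral conditions leaves the aryl triflate, pivalate and tertiary C–O bond intact.

**Step 9**
Reactants: 10
Product: 11 (2R)-2,5,8-trimethyl-2-[(4R,8R)-4,8,12-trimethyltridecyl]chroman-6-yl pivalate
Conditions: Pd2(dba)3 (2.5 mol%), Me4-tBuXPhos (10 mol%), Cs2CO3, toluene, 100 °C
Reagents that add atoms: none
Why: Proposed new method: intramolecular Buchwald–Hartwig-type C–O coupling of a hindered tertiary alkoxide with a 2,6-disubstituted aryl triflate. It proceeds by oxidative addition into Ar–OTf, alkoxide binding, then C–O reductive elimination, and a tertiary alkoxide has no α-H, so neither β-H elimination nor hydrodehalogenation competes. The carbinol C–O bond is never cleaved, so C2 stays R. The closest known reaction is Pd- or Cu-catalysed intramolecular O-arylation of 3-(2-haloaryl)propanols to 2,2-disubstituted chromans.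

**Step 10**
Reactants: 11
Product: 12 (2R,4′R,8′R)-β-tocopherol
Conditions: LiAlH4, THF, 0 °C → rt, under Ar
Reagents that add atoms: none (LiAlH4 adds only hydrogen)
Why: Hydride cleavage of the phenolic pivalate releases the C6 phenol, and the chroman ether, side chain and C2 centre are unaffected.

## Compound list
1 | (2E,7R,11R)-phytol | OC/C=C(C)/CCC[C@H](C)CCC[C@H](C)CCCC(C)C | starting material
2 | (2R,3R,7R,11R)-2,3-epoxy-3,7,11,15-tetramethylhexadecan-1-ol | C[C@]1(CCC[C@H](C)CCC[C@H](C)CCCC(C)C)O[C@@H]1CO | intermediate
3 | (2S,3R,7R,11R)-2,3-epoxy-1-iodo-3,7,11,15-tetramethylhexadecane | C[C@]1(CCC[C@H](C)CCC[C@H](C)CCCC(C)C)O[C@@H]1CI | intermediate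
4 | (3R,7R,11R)-3,7,11,15-tetramethylhexadec-1-en-3-ol | O[C@](C)(CCC[C@H](C)CCC[C@H](C)CCCC(C)C)C=C | intermediate
5 | 2,5-dimethylbenzene-1,4-diol | Cc1cc(O)c(C)cc1O | starting material
6 | 4-hydroxy-2,5-dimethylphenyl pivalate | CC(C)(C)C(=O)Oc1cc(C)c(O)cc1C | intermediate
7 | 4-hydroxy-3-iodo-2,5-dimethylphenyl pivalate | CC(C)(C)C(=O)Oc1cc(C)c(O)c(I)c1C | intermediate
8 | 3-iodo-2,5-dimethyl-4-(triflyloxy)phenyl pivalate | CC(C)(C)C(=O)Oc1cc(C)c(OS(=O)(=O)C(F)(F)F)c(I)c1C | intermediate
9 | Heck product (E-styryl tertiary alcohol) | O[C@](C)(CCC[C@H](C)CCC[C@H](C)CCCC(C)C)/C=C/c1c(C)c(OC(=O)C(C)(C)C)cc(C)c1OS(=O)(=O)C(F)(F)F | intermediate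
10 | (3R,7R,11R)-homobenzylic tertiary alcohol (aryl = 6-OPiv, 5,8-dimethyl, 8a-OTf pattern) | O[C@](C)(CCC[C@H](C)CCC[C@H](C)CCCC(C)C)CCc1c(C)c(OC(=O)C(C)(C)C)cc(C)c1OS(=O)(=O)C(F)(F)F | intermediate
11 | (2R)-2,5,8-trimethyl-2-[(4R,8R)-4,8,12-trimethyltridecyl]chroman-6-yl pivalate | Cc1cc(OC(=O)C(C)(C)C)c(C)c2c1O[C@](C)(CCC[C@H](C)CCC[C@H](C)CCCC(C)C)CC2 | intermediate
12 | (2R,4′R,8′R)-β-tocopherol | Cc1cc(O)c(C)c2c1O[C@](C)(CCC[C@H](C)CCC[C@H](C)CCCC(C)C)CC2 | target

## Totals
Total steps: 10. Longest linear sequence: 7 steps (phytol → 2 → 3 → 4 → 9 → 10 → 11 → 12, or equivalently hydroquinone → 6 → 7 → 8 → 9 → 10 → 11 → 12).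

**Three steps most likely to fail**
1. **Step 9, Pd-catalysed C–O closure.** It joins a tertiary alkoxide to a di-ortho-substituted aryl triflate. Competing S–O cleavage of the triflate and reduction of the triflate are the main dangers.
   - Fallback (different approach): make 4-(2-hydroxyaryl)butan-2-one by Heck coupling of the ortho-iodophenol with 3-buten-2-ol. Then do catalytic asymmetric Corey–Chaykovsky epoxidation, acid-promoted 6-exo opening of the epoxide by the phenol (inversion at C2), oxidation to the aldehyde, and Wittig coupling with the phytol-derived (3R,7R)-3,7,11-trimethyldodecyl phosphonium salt, then hydrogenation.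
2. **Step 7, Heck coupling.** The aryl iodide is flanked by OTf and Me, and the tertiary allylic alcohol may fragment (β-carbon elimination) or couple in low yield.
   - Fallback (different coupling): hydroborate 4 with 9-BBN, then B-alkyl Suzuki–Miyaura coupling with 8 (Pd(dppf)Cl2, K3PO4). This gives 10 directly and skips Step 8.
3. **Steps 2–3, the acid-sensitive tertiary epoxy iodide and its Zn opening.** The iodide may ionise or give iodohydrin, and E/Z impurity in the phytol would erode the C3 configuration.
   - Fallback (different stereocentre strategy): ozonolyse phytol to (6R,10R)-6,10,14-trimethylpentadecan-2-one, which converges E and Z. Then use the La/Li/biaryldiolate-catalysed asymmetric Corey–Chaykovsky epoxidation (Me3S(O)I), followed by opening with dimethylsulfonium methylide (Me3SI, n-BuLi) to reach 4.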